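Assumption: the target has no stereocentres and is achiral, so the "single enantiomer" requirement is met automatically; 7-bromoindole is taken as a commercial starting material.

**Retrosynthetic overview**
1. Target 3 ⇒ disconnect the C2–Br and C3–Br bonds (electrophilic bromination) back to commercial 7-bromoindole 1.
2. In the forward direction C3 (the most nucleophilic position) is brominated first to give 2, then C2 in the same flask.
3. No ring is formed: the indole bicycle and the C7–Br are bought intact in 1.

**Route**

Step 1
Reactants: 1 7-bromo-1H-indole
Product: 3 2,3,7-tribromo-1H-indole, via 3,7-dibromo-1H-indole 2 (not isolated)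
Conditions: NBS (2.05 equiv, recrystallised), SiO2, dry CH2Cl2, 0 °C → rt, dark, N2
Reagents that add atoms: N-bromosuccinimide (NBS), O=C1CCC(=O)N1Br
Why: Electrophilic aromatic substitution with NBS puts the first Br at the enamine-like C3 to give 2, and with C3 blocked the second Br+ ends at C2, the only free pyrrole-ring position, while the 7-Br-deactivated benzo ring is untouched at exactly two equivalents; no stereocentre is formed.

**Compound list**
1 | 7-bromo-1H-indole | Brc1cccc2cc[nH]c12 | starting material
2 | 3,7-dibromo-1H-indole | Brc1c[nH]c2c(Br)cccc12 | intermediate
3 | 2,3,7-tribromo-1H-indole | Brc1[nH]c2c(Br)cccc2c1Br | target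

**Totals**
Total step count: 1
Longest linear sequence: 1 step

**Steps most likely to fail**
The route has only one step, so this list has a single entry.

Step 1 can fail in three ways:
- over-bromination of the benzo ring at C5 or C6 if NBS is in excess;
- oxidation to oxindole or isatin-type products if water is present;
- decomposition of the free N–H 2,3-dibromoindole on acidic silica or on storage; it should be filtered quickly, chromatographed on base-washed silica and kept cold and dark.

Fallback for step 1: it sets out from compound 1 and comes back to the route at compound 3. It replaces the double electrophilic bromination by an N-protected, directed-metalation sequence in which each bromine is placed separately.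
- Compound 1 is N-sulfonylated (NaH, PhSO2Cl, THF, 0 °C → rt) to give 7-bromo-1-(phenylsulfonyl)-1H-indole F1.
- Br2 in CH2Cl2 at rt brominates only C3 of the deactivated N-sulfonylindole, giving 3,7-dibromo-1-(phenylsulfonyl)-1H-indole F2.
- LDA (1.1 equiv, THF, −78 °C) removes the acidic C2–H; an amide base does not undergo halogen–metal exchange with the aryl bromides. The 2-lithio species is quenched with 1,2-dibromotetrachloroethane to give 2,3,7-tribromo-1-(phenylsulfonyl)-1H-indole F3.
- Aqueous NaOH in THF at 40 °C cleaves the activated sulfonamide and returns the route to 3.

**Further compounds**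
F1 | step 1 | 7-bromo-1-(phenylsulfonyl)-1H-indole | O=S(=O)(c1ccccc1)n1ccc2cccc(Br)c21
F2 | step 1 | 3,7-dibromo-1-(phenylsulfonyl)-1H-indole | O=S(=O)(c1ccccc1)n1cc(Br)c2cccc(Br)c21
F3 | step 1 | 2,3,7-tribromo-1-(phenylsulfonyl)-1H-indole | O=S(=O)(c1ccccc1)n1c(Br)c(Br)c2cccc(Br)c21
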